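**Retrosynthetic overview**

1. Endgame: the quinone is unveiled from a 2,5-dimethoxy-3-methylphenyl ring with (NH4)2Ce(NO3)6 after C5 acetylation and C14–O desilylation; C1–C2 comes from zirconium-catalysed carboalumination of a terminal C2≡C3 alkyne and nickel-catalysed coupling with a benzylic chloride (chain numbered C1 = ArCH2 to C15 = CMe2; oxolane = O, C12, C13, C14, C15).
2. C4–C5 and the C5 stereocentre come from catalyst-controlled propargylation of a C5 enal; the 6E and 10E alkenes come from two further alkyne carboaluminations, joined at C9–C10 by a Negishi coupling with a homopropargylzinc.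
3. C11–C12 comes from alkynylation of the oxolanyl oxocarbenium ion (from a lactol acetate), cis to the C14 silyloxy group; the lactone comes from RuO4 oxidation of the only ring CH2 next to oxygen (C12).
4. Rings: the oxolane is the first ring made and is not closed at its final size. The three-membered oxirane of (R)-prenol epoxide is expanded to the five-membered ring by a Payne-relayed sulfoxonium-ylide homologation (oxirane O, C14 and C15 are kept; C13 and the ylide carbon C12 are inserted). The benzene ring is bought and becomes the quinone last.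
5. Enabling feature: the free C13 hydroxymethyl beside the C14–C15 oxirane with its gem-dimethyl carbon. Payne migration moves the oxirane to C13–C14 (inversion at C14) and releases the former oxirane oxygen as a tertiary alkoxide on C15, set up for 5-exo-tet closure onto C12.

Key step: step 2

Remark on the chemistry: the target is read as (5S,12S,14S) with 2E,6E,10E, the C12 and C14 substituents being cis on the oxolane. The cis outcome of step 6 is assumed from the inside-attack model for five-membered oxocarbenium ions with a pseudoaxial C14 oxygen substituent.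

**Route**

Step 1
Reactants: 1 3-methylbut-2-en-1-ol (prenol)
Product: 2 [(2R)-3,3-dimethyloxiran-2-yl]methanol
Conditions: Ti(OiPr)4 (cat.), D-(−)-diisopropyl tartrate (cat.), t-BuOOH, 4 Å MS, CH2Cl2, −20 °C
Reagents that add atoms: tert-butyl hydroperoxide, CC(C)(C)OO
Why: Sharpless asymmetric epoxidation of the allylic alcohol; the titanium/D-tartrate complex should deliver oxygen to the alkene face that gives the 2R oxirane.

Step 2
Reactants: 2 [(2R)-3,3-dimethyloxiran-2-yl]methanol
Product: 4 (3S)-2,2-dimethyloxolan-3-ol, via sodium 2-[(2S)-oxiran-2-yl]propan-2-olate 3 (not isolated)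
Conditions: Me3S(O)I, NaH, DMSO, rt then 85 °C
Reagents that add atoms: trimethylsulfoxonium iodide, C[S+](C)(C)=O.[I-]
Why: Payne rearrangement (intramolecular SN2 at C14 with inversion) turns the alkoxide of 2 into the terminal oxirane 3 with a tertiary alkoxide on C15; dimethylsulfoxonium methylide then opens 3 at the unhindered C13, and the C15 alkoxide displaces dimethyl sulfoxide from the ylide-derived carbon C12. The closest known reaction type is the sulfoxonium-ylide ring expansion of 2,3-epoxy alcohols to 3-hydroxytetrahydrofurans, an extension of the Corey–Chaykovsky oxirane-to-oxetane homologation. The oxolane closes 5-exo-tet (oxygen on C15 onto C12), which should outrun the 4-exo-tet closure of the C14 alkoxide to an oxetane. The only stereocentre, C14, is set stereospecifically by the invertive Payne step, so the 2R oxirane should give the 3S oxolanol. The step needs ylide attack on the Payne isomer 3 and not on the trisubstituted oxirane of 2; the neopentyl-type hindrance at C14 of 2 and the higher reactivity of the monosubstituted oxirane should secure this under Curtin–Hammett conditions.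

Step 3
Reactants: 4 (3S)-2,2-dimethyloxolan-3-ol
Product: 5 tert-butyl{[(3S)-2,2-dimethyloxolan-3-yl]oxy}dimethylsilane
Conditions: t-BuMe2SiOTf, 2,6-lutidine, CH2Cl2, 0 °C
Reagents that add atoms: tert-butyldimethylsilyl trifluoromethanesulfonate, CC(C)(C)[Si](C)(C)OS(=O)(=O)C(F)(F)F
Why: silyl triflate silylation of the hindered secondary alcohol, which does not touch the stereocentre.

Step 4
Reactants: 5 tert-butyl{[(3S)-2,2-dimethyloxolan-3-yl]oxy}dimethylsilane
Product: 6 (4S)-4-[(tert-butyldimethylsilyl)oxy]-5,5-dimethyloxolan-2-one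
Conditions: RuCl3·xH2O (cat.), NaIO4, CCl4/MeCN/H2O, rt (RuO4 formed in situ)
Reagents that add atoms: sodium periodate, [Na+].[O-]I(=O)(=O)=O
Why: ruthenium tetroxide oxidation of a cyclic ether to the lactone; C12 is the only CH2 next to the ring oxygen because the other α-carbon is quaternary, and the silyl ether should be tolerated.

Step 5
Reactants: 6 (4S)-4-[(tert-butyldimethylsilyl)oxy]-5,5-dimethyloxolan-2-one
Product: 8 (4S)-4-[(tert-butyldimethylsilyl)oxy]-5,5-dimethyloxolan-2-yl acetate (both anomers), via diisobutylaluminium lactolate 7 (not isolated)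
Conditions: i-Bu2AlH, CH2Cl2, −78 °C; then pyridine, 4-(dimethylamino)pyridine (cat.), Ac2O, −78 °C to 0 °C
Reagents that add atoms: acetic anhydride, CC(=O)OC(C)=O
Why: one-pot reductive acetylation; the aluminium lactolate from half-reduction of the lactone is trapped as the anomeric acetate before ring-opening or over-reduction.

Step 6
Reactants: 8 (4S)-4-[(tert-butyldimethylsilyl)oxy]-5,5-dimethyloxolan-2-yl acetate
Product: 9 tert-butyl({(3S,5S)-2,2-dimethyl-5-[(trimethylsilyl)ethynyl]oxolan-3-yl}oxy)dimethylsilane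
Conditions: Me3SiC≡CSnBu3, BF3·OEt2, CH2Cl2, −78 °C to −40 °C
Reagents that add atoms: trimethyl[(tributylstannyl)ethynyl]silane, C[Si](C)(C)C#C[Sn](CCCC)(CCCC)CCCC
Why: Lewis-acid ionisation to the oxocarbenium ion and ipso-attack of the alkynylstannane (C-glycosylation type); inside attack on the envelope with the C14 silyloxy group pseudoaxial should place the alkyne cis to that group and set C12 as S, the minor epimer being removed by chromatography.

Step 7
Reactants: 9 tert-butyl({(3S,5S)-2,2-dimethyl-5-[(trimethylsilyl)ethynyl]oxolan-3-yl}oxy)dimethylsilane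
Product: 10 tert-butyl{[(3S,5S)-5-ethynyl-2,2-dimethyloxolan-3-yl]oxy}dimethylsilane
Conditions: K2CO3, MeOH, rt
Reagents that add atoms: none
Why: methanolysis of the alkynyl C–Si bond, which should leave the silyl ether intact.

Step 8
Reactants: 10 tert-butyl{[(3S,5S)-5-ethynyl-2,2-dimethyloxolan-3-yl]oxy}dimethylsilane
Product: 12 tert-butyl({(3S,5S)-5-[(1E)-1-iodoprop-1-en-2-yl]-2,2-dimethyloxolan-3-yl}oxy)dimethylsilane, via dimethylalkenylalane 11 (not isolated)
Conditions: AlMe3, Cp2ZrCl2, CH2Cl2, 0 °C to rt; then I2, THF, −30 °C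
Reagents that add atoms: trimethylaluminium, C[Al](C)C; iodine, [I][I]
Why: zirconium-catalysed carboalumination (Negishi) adds methyl and aluminium syn across the terminal alkyne with methyl on C11, and iodinolysis with retention should give the 10E iodide.

Step 9
Reactants: 12 tert-butyl({(3S,5S)-5-[(1E)-1-iodoprop-1-en-2-yl]-2,2-dimethyloxolan-3-yl}oxy)dimethylsilane; 13 (4-bromobut-1-yn-1-yl)trimethylsilane
Product: 15 tert-butyl({(3S,5S)-2,2-dimethyl-5-[(2E)-7-(trimethylsilyl)hept-2-en-6-yn-2-yl]oxolan-3-yl}oxy)dimethylsilane, via [4-(trimethylsilyl)but-3-yn-1-yl]zinc bromide 14 (not isolated)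
Conditions: 13, Zn dust, I2 (cat.), DMA, 60 °C; then 12, PdCl2(dppf) (cat.), THF, rt
Reagents that add atoms: none
Why: Negishi coupling of a primary alkylzinc with the alkenyl iodide forms C9–C10 with retention of the alkene geometry.

Step 10
Reactants: 15 tert-butyl({(3S,5S)-2,2-dimethyl-5-[(2E)-7-(trimethylsilyl)hept-2-en-6-yn-2-yl]oxolan-3-yl}oxy)dimethylsilane
Product: 16 tert-butyl({(3S,5S)-5-[(2E)-hept-2-en-6-yn-2-yl]-2,2-dimethyloxolan-3-yl}oxy)dimethylsilane
Conditions: K2CO3, MeOH, rt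
Reagents that add atoms: none
Why: methanolysis of the alkynylsilane frees the terminal alkyne for the next carboalumination.

Step 11
Reactants: 16 tert-butyl({(3S,5S)-5-[(2E)-hept-2-en-6-yn-2-yl]-2,2-dimethyloxolan-3-yl}oxy)dimethylsilane
Product: 18 (2E,6E)-7-[(2S,4S)-4-{[tert-butyl(dimethyl)silyl]oxy}-5,5-dimethyloxolan-2-yl]-3-methylocta-2,6-dien-1-ol, via dimethylalkenylalane 17 (not isolated)
Conditions: AlMe3, Cp2ZrCl2 (cat.), CH2Cl2, 0 °C to rt; then n-BuLi, THF/hexane, −78 °C; then (CH2O)n, rt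
Reagents that add atoms: trimethylaluminium, C[Al](C)C; formaldehyde (as paraformaldehyde), C=O
Why: syn-carboalumination (Negishi) places methyl on C7 and aluminium on C6, and the derived alkenylalanate adds to formaldehyde with retention, which should give the 6E allylic alcohol with C5 in place.

Step 12
Reactants: 18 (2E,6E)-7-[(2S,4S)-4-{[tert-butyl(dimethyl)silyl]oxy}-5,5-dimethyloxolan-2-yl]-3-methylocta-2,6-dien-1-ol
Product: 19 (2E,6E)-7-[(2S,4S)-4-{[tert-butyl(dimethyl)silyl]oxy}-5,5-dimethyloxolan-2-yl]-3-methylocta-2,6-dienal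
Conditions: MnO2, CH2Cl2, rt
Reagents that add atoms: none
Why: manganese dioxide oxidises the allylic alcohol selectively and should not isomerise the alkene.

Step 13
Reactants: 19 (2E,6E)-7-[(2S,4S)-4-{[tert-butyl(dimethyl)silyl]oxy}-5,5-dimethyloxolan-2-yl]-3-methylocta-2,6-dienal
Product: 20 (4S,5E,9E)-10-[(2S,4S)-4-{[tert-butyl(dimethyl)silyl]oxy}-5,5-dimethyloxolan-2-yl]-6-methylundeca-5,9-dien-1-yn-4-ol
Conditions: allenylboronic acid pinacol ester, (S)-3,3′-bis(2,4,6-triisopropylphenyl)-1,1′-binaphthyl-2,2′-diyl hydrogen phosphate (10 mol %), 4 Å MS, toluene, 0 °C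
Reagents that add atoms: allenylboronic acid pinacol ester, C=C=CB1OC(C)(C)C(C)(C)O1
Why: chiral phosphoric acid-catalysed propargylation through a closed six-membered SE2′ transition state; the catalyst enantiomer is chosen to direct the allenylboronate to the Si face of the enal, which should set C5 as S.

Step 14
Reactants: 21 4-methoxy-2-methylphenol
Product: 22 2-(hydroxymethyl)-4-methoxy-6-methylphenol
Conditions: aq. HCHO (37 %), NaOH, H2O, rt
Reagents that add atoms: formaldehyde, C=O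
Why: Lederer–Manasse hydroxymethylation of the phenoxide at the only free ortho position, the para position being blocked by methoxy.

Step 15
Reactants: 22 2-(hydroxymethyl)-4-methoxy-6-methylphenol
Product: 23 (2,5-dimethoxy-3-methylphenyl)methanol
Conditions: MeI, K2CO3, acetone, reflux
Reagents that add atoms: iodomethane, [CH3]I
Why: Williamson etherification; only the far more acidic phenol is deprotonated by carbonate, so the benzylic alcohol should stay free.

Step 16
Reactants: 23 (2,5-dimethoxy-3-methylphenyl)methanol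
Product: 24 1-(chloromethyl)-2,5-dimethoxy-3-methylbenzene
Conditions: SOCl2, CH2Cl2, 0 °C
Reagents that add atoms: thionyl chloride, O=S(Cl)Cl
Why: chlorination of an electron-rich benzylic alcohol through its chlorosulfite.

Step 17
Reactants: 20 (4S,5E,9E)-10-[(2S,4S)-4-{[tert-butyl(dimethyl)silyl]oxy}-5,5-dimethyloxolan-2-yl]-6-methylundeca-5,9-dien-1-yn-4-ol; 24 1-(chloromethyl)-2,5-dimethoxy-3-methylbenzene
Product: 26 (2E,5S,6E,10E)-11-[(2S,4S)-4-{[tert-butyl(dimethyl)silyl]oxy}-5,5-dimethyloxolan-2-yl]-1-(2,5-dimethoxy-3-methylphenyl)-3,7-dimethyldodeca-2,6,10-trien-5-ol, via dialuminated alkenylalane 25 (not isolated)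
Conditions: AlMe3 (3.5 equiv), Cp2ZrCl2 (cat.), CH2Cl2, 0 °C to rt; then 24, NiCl2(PPh3)2 (cat.) reduced with n-BuLi to zerovalent nickel, THF, rt
Reagents that add atoms: trimethylaluminium, C[Al](C)C
Why: the aluminium alkoxide of the homopropargylic alcohol undergoes syn-carboalumination (Negishi; methyl on C3, aluminium on C2) at or below room temperature, and nickel-catalysed cross-coupling of the alkenylalane with the benzylic chloride should form C1–C2 with retention, giving the 2E alkene.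

Step 18
Reactants: 26 (2E,5S,6E,10E)-11-[(2S,4S)-4-{[tert-butyl(dimethyl)silyl]oxy}-5,5-dimethyloxolan-2-yl]-1-(2,5-dimethoxy-3-methylphenyl)-3,7-dimethyldodeca-2,6,10-trien-5-ol
Product: 27 (2E,5S,6E,10E)-11-[(2S,4S)-4-{[tert-butyl(dimethyl)silyl]oxy}-5,5-dimethyloxolan-2-yl]-1-(2,5-dimethoxy-3-methylphenyl)-3,7-dimethyldodeca-2,6,10-trien-5-yl acetate
Conditions: Ac2O, pyridine, 4-(dimethylamino)pyridine (cat.), CH2Cl2, 0 °C to rt
Reagents that add atoms: acetic anhydride, CC(=O)OC(C)=O
Why: acylation of the only free hydroxyl, with no bond to C5 broken, so the S configuration is kept.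

Step 19
Reactants: 27 (2E,5S,6E,10E)-11-[(2S,4S)-4-{[tert-butyl(dimethyl)silyl]oxy}-5,5-dimethyloxolan-2-yl]-1-(2,5-dimethoxy-3-methylphenyl)-3,7-dimethyldodeca-2,6,10-trien-5-yl acetate
Product: 28 (2E,5S,6E,10E)-1-(2,5-dimethoxy-3-methylphenyl)-11-[(2S,4S)-4-hydroxy-5,5-dimethyloxolan-2-yl]-3,7-dimethyldodeca-2,6,10-trien-5-yl acetate
Conditions: HF·pyridine, pyridine/THF, 0 °C to rt
Reagents that add atoms: none
Why: fluoride-driven cleavage of the silyl ether under buffered, non-basic conditions that should spare the allylic acetate.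

Step 20
Reactants: 28 (2E,5S,6E,10E)-1-(2,5-dimethoxy-3-methylphenyl)-11-[(2S,4S)-4-hydroxy-5,5-dimethyloxolan-2-yl]-3,7-dimethyldodeca-2,6,10-trien-5-yl acetate
Product: 29 (2E,5S,6E,10E)-11-[(2S,4S)-4-hydroxy-5,5-dimethyloxolan-2-yl]-3,7-dimethyl-1-(5-methyl-3,6-dioxocyclohexa-1,4-dien-1-yl)dodeca-2,6,10-trien-5-yl acetate (CNP0106310.2)
Conditions: (NH4)2Ce(NO3)6, MeCN/H2O, 0 °C
Reagents that add atoms: water, O
Why: oxidative demethylation of the 1,4-dimethoxyarene by ceric ammonium nitrate through the arene radical cation and attack of water, which should leave the alkenes, the acetate and the secondary alcohol untouched in a short, cold reaction.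

**Compound list**

1 | 3-methylbut-2-en-1-ol (prenol) | CC(C)=CCO | starting material
2 | [(2R)-3,3-dimethyloxiran-2-yl]methanol | OC[C@H]1OC1(C)C | intermediate
3 | sodium 2-[(2S)-oxiran-2-yl]propan-2-olate (not isolated) | CC(C)([O-])[C@@H]1CO1.[Na+] | intermediate
4 | (3S)-2,2-dimethyloxolan-3-ol | C1C[C@H](O)C(C)(C)O1 | intermediate
5 | tert-butyl{[(3S)-2,2-dimethyloxolan-3-yl]oxy}dimethylsilane | C1C[C@H](O[Si](C)(C)C(C)(C)C)C(C)(C)O1 | intermediate
6 | (4S)-4-[(tert-butyldimethylsilyl)oxy]-5,5-dimethyloxolan-2-one | O=C1C[C@H](O[Si](C)(C)C(C)(C)C)C(C)(C)O1 | intermediate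
7 | diisobutylaluminium (4S)-4-[(tert-butyldimethylsilyl)oxy]-5,5-dimethyloxolan-2-olate (not isolated) | CC(C)C[Al](CC(C)C)OC1C[C@H](O[Si](C)(C)C(C)(C)C)C(C)(C)O1 | intermediate
8 | (4S)-4-[(tert-butyldimethylsilyl)oxy]-5,5-dimethyloxolan-2-yl acetate (both anomers) | CC(=O)OC1C[C@H](O[Si](C)(C)C(C)(C)C)C(C)(C)O1 | intermediate
9 | tert-butyl({(3S,5S)-2,2-dimethyl-5-[(trimethylsilyl)ethynyl]oxolan-3-yl}oxy)dimethylsilane | C[Si](C)(C)C#C[C@@H]1C[C@H](O[Si](C)(C)C(C)(C)C)C(C)(C)O1 | intermediate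
10 | tert-butyl{[(3S,5S)-5-ethynyl-2,2-dimethyloxolan-3-yl]oxy}dimethylsilane | C#C[C@@H]1C[C@H](O[Si](C)(C)C(C)(C)C)C(C)(C)O1 | intermediate
11 | {(1E)-2-[(2S,4S)-4-{[tert-butyl(dimethyl)silyl]oxy}-5,5-dimethyloxolan-2-yl]prop-1-en-1-yl}dimethylalumane (not isolated) | C[Al](C)/C=C(\C)[C@@H]1C[C@H](O[Si](C)(C)C(C)(C)C)C(C)(C)O1 | intermediate
12 | tert-butyl({(3S,5S)-5-[(1E)-1-iodoprop-1-en-2-yl]-2,2-dimethyloxolan-3-yl}oxy)dimethylsilane | I/C=C(\C)[C@@H]1C[C@H](O[Si](C)(C)C(C)(C)C)C(C)(C)O1 | intermediate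
13 | (4-bromobut-1-yn-1-yl)trimethylsilane | C[Si](C)(C)C#CCCBr | starting material
14 | [4-(trimethylsilyl)but-3-yn-1-yl]zinc bromide (not isolated) | C[Si](C)(C)C#CCC[Zn]Br | intermediate
15 | tert-butyl({(3S,5S)-2,2-dimethyl-5-[(2E)-7-(trimethylsilyl)hept-2-en-6-yn-2-yl]oxolan-3-yl}oxy)dimethylsilane | C[Si](C)(C)C#CCC/C=C(\C)[C@@H]1C[C@H](O[Si](C)(C)C(C)(C)C)C(C)(C)O1 | intermediate
16 | tert-butyl({(3S,5S)-5-[(2E)-hept-2-en-6-yn-2-yl]-2,2-dimethyloxolan-3-yl}oxy)dimethylsilane | C#CCC/C=C(\C)[C@@H]1C[C@H](O[Si](C)(C)C(C)(C)C)C(C)(C)O1 | intermediate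
17 | {(1E,5E)-6-[(2S,4S)-4-{[tert-butyl(dimethyl)silyl]oxy}-5,5-dimethyloxolan-2-yl]-2-methylhepta-1,5-dien-1-yl}dimethylalumane (not isolated) | C[Al](C)/C=C(\C)CC/C=C(\C)[C@@H]1C[C@H](O[Si](C)(C)C(C)(C)C)C(C)(C)O1 | intermediate
18 | (2E,6E)-7-[(2S,4S)-4-{[tert-butyl(dimethyl)silyl]oxy}-5,5-dimethyloxolan-2-yl]-3-methylocta-2,6-dien-1-ol | OC/C=C(\C)CC/C=C(\C)[C@@H]1C[C@H](O[Si](C)(C)C(C)(C)C)C(C)(C)O1 | intermediate
19 | (2E,6E)-7-[(2S,4S)-4-{[tert-butyl(dimethyl)silyl]oxy}-5,5-dimethyloxolan-2-yl]-3-methylocta-2,6-dienal | O=C/C=C(\C)CC/C=C(\C)[C@@H]1C[C@H](O[Si](C)(C)C(C)(C)C)C(C)(C)O1 | intermediate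
20 | (4S,5E,9E)-10-[(2S,4S)-4-{[tert-butyl(dimethyl)silyl]oxy}-5,5-dimethyloxolan-2-yl]-6-methylundeca-5,9-dien-1-yn-4-ol | O[C@H](/C=C(\C)CC/C=C(\C)[C@@H]1C[C@H](O[Si](C)(C)C(C)(C)C)C(C)(C)O1)CC#C | intermediate
21 | 4-methoxy-2-methylphenol | COc1ccc(O)c(C)c1 | starting material
22 | 2-(hydroxymethyl)-4-methoxy-6-methylphenol | COc1cc(C)c(O)c(CO)c1 | intermediate
23 | (2,5-dimethoxy-3-methylphenyl)methanol | COc1cc(C)c(OC)c(CO)c1 | intermediate
24 | 1-(chloromethyl)-2,5-dimethoxy-3-methylbenzene | COc1cc(C)c(OC)c(CCl)c1 | intermediate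
25 | dimethylaluminium (1E,4S,5E,9E)-1-(dimethylalumanyl)-2,6-dimethyl-10-[(2S,4S)-4-{[tert-butyl(dimethyl)silyl]oxy}-5,5-dimethyloxolan-2-yl]undeca-1,5,9-trien-4-olate (not isolated) | C[Al](C)O[C@H](/C=C(\C)CC/C=C(\C)[C@@H]1C[C@H](O[Si](C)(C)C(C)(C)C)C(C)(C)O1)C/C(C)=C/[Al](C)C | intermediate
26 | (2E,5S,6E,10E)-11-[(2S,4S)-4-{[tert-butyl(dimethyl)silyl]oxy}-5,5-dimethyloxolan-2-yl]-1-(2,5-dimethoxy-3-methylphenyl)-3,7-dimethyldodeca-2,6,10-trien-5-ol | O[C@H](/C=C(\C)CC/C=C(\C)[C@@H]1C[C@H](O[Si](C)(C)C(C)(C)C)C(C)(C)O1)C/C(C)=C/Cc1cc(OC)cc(C)c1OC | intermediate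
27 | (2E,5S,6E,10E)-11-[(2S,4S)-4-{[tert-butyl(dimethyl)silyl]oxy}-5,5-dimethyloxolan-2-yl]-1-(2,5-dimethoxy-3-methylphenyl)-3,7-dimethyldodeca-2,6,10-trien-5-yl acetate | CC(=O)O[C@H](/C=C(\C)CC/C=C(\C)[C@@H]1C[C@H](O[Si](C)(C)C(C)(C)C)C(C)(C)O1)C/C(C)=C/Cc1cc(OC)cc(C)c1OC | intermediate
28 | (2E,5S,6E,10E)-1-(2,5-dimethoxy-3-methylphenyl)-11-[(2S,4S)-4-hydroxy-5,5-dimethyloxolan-2-yl]-3,7-dimethyldodeca-2,6,10-trien-5-yl acetate | CC(=O)O[C@H](/C=C(\C)CC/C=C(\C)[C@@H]1C[C@H](O)C(C)(C)O1)C/C(C)=C/Cc1cc(OC)cc(C)c1OC | intermediate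
29 | (2E,5S,6E,10E)-11-[(2S,4S)-4-hydroxy-5,5-dimethyloxolan-2-yl]-3,7-dimethyl-1-(5-methyl-3,6-dioxocyclohexa-1,4-dien-1-yl)dodeca-2,6,10-trien-5-yl acetate | CC(=O)O[C@H](/C=C(\C)CC/C=C(\C)[C@@H]1C[C@H](O)C(C)(C)O1)C/C(C)=C/CC1=CC(=O)C=C(C)C1=O | target

**Step count and risks**

Total step count: 20. Longest linear sequence: 17 steps (steps 1–13 and 17–20); steps 14–16 make the arene partner 24.

The three steps most likely to fail:

Step 6. The risk is poor facial selectivity in the addition to the oxocarbenium ion: the bulky silyloxy group next to the gem-dimethyl carbon may not hold the pseudoaxial position that the inside-attack model needs, so C12 epimers could form in comparable amounts. The fallback sets C12 by reagent control and an invertive ring closure, and sets out from lactone 6. Addition of LiC≡CSiMe3 (THF, −78 °C) should stop at the ketone stage and give (5S)-5-[(tert-butyldimethylsilyl)oxy]-6-hydroxy-6-methyl-1-(trimethylsilyl)hept-1-yn-3-one F1, in equilibrium with its cyclic hemiketal. Noyori asymmetric transfer hydrogenation with RuCl[(R,R)-TsDPEN](p-cymene) in i-PrOH should give (3R,5S)-5-[(tert-butyldimethylsilyl)oxy]-6-methyl-1-(trimethylsilyl)hept-1-yne-3,6-diol F2. The secondary propargylic hydroxyl is mesylated selectively (MsCl, Et3N, CH2Cl2, −20 °C) to (3R,5S)-5-[(tert-butyldimethylsilyl)oxy]-6-hydroxy-6-methyl-1-(trimethylsilyl)hept-1-yn-3-yl methanesulfonate F3. NaH (THF, 0 °C) should then close the oxolane by 5-exo-tet SN2 displacement by the tertiary alkoxide with inversion at C12, which comes back to the route at 9.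

Step 13. The risk is insufficient enantiofacial discrimination, because a β,β-disubstituted aliphatic enal is a less well-matched substrate for the phosphoric acid catalyst than aryl aldehydes, giving a C5 epimer mixture that is hard to separate. The fallback sets out from enal 19. A zinc-mediated Barbier propargylation (propargyl bromide, Zn, THF/aq. NH4Cl) should give (4RS,5E,9E)-10-[(2S,4S)-4-{[tert-butyl(dimethyl)silyl]oxy}-5,5-dimethyloxolan-2-yl]-6-methylundeca-5,9-dien-1-yn-4-ol F4 as both C4 epimers. Sharpless kinetic resolution (Ti(OiPr)4, D-(−)-diisopropyl tartrate, t-BuOOH 0.6 equiv, CH2Cl2, −20 °C) should epoxidise the 4R epimer to (1R)-1-[(2R,3R)-3-{(3E)-4-[(2S,4S)-4-{[tert-butyl(dimethyl)silyl]oxy}-5,5-dimethyloxolan-2-yl]pent-3-en-1-yl}-3-methyloxiran-2-yl]but-3-yn-1-ol F5. The slow-reacting 4S epimer is recovered, and the route is rejoined at 20.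

Step 17. The risk is incomplete carboalumination or protodemetalation of the alkoxide-bearing alkenylalane before nickel-catalysed coupling, which would leave reduced 1,1-disubstituted alkene and unreacted benzylic chloride in a one-pot operation that cannot be purified midway. The fallback separates the two events and inverts the coupling polarity, and sets out from 20. Carboalumination as in step 17 followed by iodinolysis (I2, THF, −30 °C) should give the isolable (1E,4S,5E,9E)-10-[(2S,4S)-4-{[tert-butyl(dimethyl)silyl]oxy}-5,5-dimethyloxolan-2-yl]-1-iodo-2,6-dimethylundeca-1,5,9-trien-4-ol F6. Chloride 24 is converted with Zn dust and LiCl in THF into (2,5-dimethoxy-3-methylbenzyl)zinc chloride F7. Negishi coupling of F6 with excess F7 under Pd(PPh3)4 catalysis (zerovalent palladium, THF, rt) should form C1–C2 with retention and comes back to the route at 26.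

**Further compounds**

F1 | step 6 | (5S)-5-[(tert-butyldimethylsilyl)oxy]-6-hydroxy-6-methyl-1-(trimethylsilyl)hept-1-yn-3-one | C[Si](C)(C)C#CC(=O)C[C@H](O[Si](C)(C)C(C)(C)C)C(C)(C)O
F2 | step 6 | (3R,5S)-5-[(tert-butyldimethylsilyl)oxy]-6-methyl-1-(trimethylsilyl)hept-1-yne-3,6-diol | C[Si](C)(C)C#C[C@H](O)C[C@H](O[Si](C)(C)C(C)(C)C)C(C)(C)O
F3 | step 6 | (3R,5S)-5-[(tert-butyldimethylsilyl)oxy]-6-hydroxy-6-methyl-1-(trimethylsilyl)hept-1-yn-3-yl methanesulfonate | C[Si](C)(C)C#C[C@H](OS(C)(=O)=O)C[C@H](O[Si](C)(C)C(C)(C)C)C(C)(C)O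
F4 | step 13 | (4RS,5E,9E)-10-[(2S,4S)-4-{[tert-butyl(dimethyl)silyl]oxy}-5,5-dimethyloxolan-2-yl]-6-methylundeca-5,9-dien-1-yn-4-ol | OC(/C=C(\C)CC/C=C(\C)[C@@H]1C[C@H](O[Si](C)(C)C(C)(C)C)C(C)(C)O1)CC#C
F5 | step 13 | (1R)-1-[(2R,3R)-3-{(3E)-4-[(2S,4S)-4-{[tert-butyl(dimethyl)silyl]oxy}-5,5-dimethyloxolan-2-yl]pent-3-en-1-yl}-3-methyloxiran-2-yl]but-3-yn-1-ol | C#CC[C@@H](O)[C@H]1O[C@]1(C)CC/C=C(\C)[C@@H]2C[C@H](O[Si](C)(C)C(C)(C)C)C(C)(C)O2
F6 | step 17 | (1E,4S,5E,9E)-10-[(2S,4S)-4-{[tert-butyl(dimethyl)silyl]oxy}-5,5-dimethyloxolan-2-yl]-1-iodo-2,6-dimethylundeca-1,5,9-trien-4-ol | O[C@H](/C=C(\C)CC/C=C(\C)[C@@H]1C[C@H](O[Si](C)(C)C(C)(C)C)C(C)(C)O1)C/C(C)=C/I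
F7 | step 17 | (2,5-dimethoxy-3-methylbenzyl)zinc chloride | COc1cc(C)c(OC)c(C[Zn]Cl)c1
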